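The flavone is cut through its pyranone ring C (O1, C2, C3, C4, C4a, C8a). C4 comes from carbon monoxide, C2–C3 from a B-ring arylacetylene, and O1 with C8a/C4a from an ortho-iodophenol whose A ring is already fully substituted. One palladium-catalysed carbonylative alkyne coupling with in-flask oxa-Michael closure forges C4a–C4, C4–C3 and O1–C2, joining both arenes and closing ring C. The precursor is 2-iodo-3,4,5,6-tetramethoxyphenol, carried as its O-acetate (more reactive towards Pd(0), less oxidation-prone, cleaved by the amine in the same flask), with 1,4-bis(benzyloxy)-2-ethynyl-5-methoxybenzene. One boron trichloride treatment then frees the peri C5 hydroxyl and both B-ring phenols.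

Key step: step 7

Assumption: the target has no stereocentre or other stereogenic element, so it is one achiral compound and no step needs stereocontrol.

Step 1
Reactants: 1 1,2,3,4-tetramethoxybenzene
Product: 4 2,3,4,5-tetramethoxyphenol, via aryllithium 2 (not isolated), via lithium aryltrimethoxyborate 3 (not isolated)
Conditions: n-BuLi, TMEDA, THF, 0 °C; B(OMe)3, −78 °C → rt; then AcOH, 30% aq. H2O2, 0 °C → rt
Reagents that add atoms: hydrogen peroxide, OO
Why: Directed ortho-metalation followed by borylation and oxidation: the two ring hydrogens of 1 are equivalent and each is ortho to a methoxy group, so one aryllithium should form, and the borate is oxidised by the usual 1,2-aryl shift from boron to oxygen.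

Step 2
Reactants: 4 2,3,4,5-tetramethoxyphenol
Product: 5 2-iodo-3,4,5,6-tetramethoxyphenol
Conditions: NIS (1.05 equiv), MeCN, 0 °C, dark
Reagents that add atoms: N-iodosuccinimide, O=C1CCC(=O)N1I
Why: Electrophilic aromatic iodination at the only unsubstituted ring carbon, which is ortho to the free hydroxyl, so regiochemistry is fixed, and a mild non-acidic iodonium source at low temperature should limit oxidation of the electron-rich phenol.

Step 3
Reactants: 5 2-iodo-3,4,5,6-tetramethoxyphenol
Product: 6 2-iodo-3,4,5,6-tetramethoxyphenyl acetate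
Conditions: Ac2O, pyridine, DMAP (cat.), CH2Cl2, rt
Reagents that add atoms: acetic anhydride, CC(=O)OC(C)=O
Why: DMAP-catalysed O-acylation of the hindered phenol; the acetate lowers the electron density of the ring for oxidative addition and masks the oxidation-prone phenol until the amine of step 7 removes it.

Step 4
Reactants: 7 methoxyhydroquinone (2-methoxybenzene-1,4-diol)
Product: 8 1,4-bis(benzyloxy)-2-methoxybenzene
Conditions: BnBr (2.3 equiv), K2CO3, degassed DMF, N2, rt → 60 °C
Reagents that add atoms: benzyl bromide, BrCc1ccccc1
Why: Williamson ether synthesis on both phenols, run under nitrogen because the hydroquinone anion is readily oxidised to the quinone by air.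

Step 5
Reactants: 8 1,4-bis(benzyloxy)-2-methoxybenzene
Product: 10 2,5-bis(benzyloxy)-4-methoxybenzaldehyde, via aryl iminium chloride 9 (not isolated)
Conditions: POCl3, DMF, 0 → 70 °C; then H2O, rt
Reagents that add atoms: N,N-dimethylformamide, CN(C)C=O; water, O
Why: Vilsmeier–Haack formylation at C5 of 8, which is para to the methoxy group and ortho to a benzyloxy group and is the most nucleophilic unhindered position (as in the formylation of 1,2,4-trimethoxybenzene), under conditions that benzyl ethers tolerate.

Step 6
Reactants: 10 2,5-bis(benzyloxy)-4-methoxybenzaldehyde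
Product: 11 1,4-bis(benzyloxy)-2-ethynyl-5-methoxybenzene
Conditions: dimethyl (1-diazo-2-oxopropyl)phosphonate, K2CO3, MeOH/THF, rt
Reagents that add atoms: dimethyl (1-diazo-2-oxopropyl)phosphonate, CC(=O)C(=[N+]=[N-])P(=O)(OC)OC
Why: Seyferth–Gilbert homologation in the Ohira–Bestmann variant: methanolysis of the reagent releases the diazomethylphosphonate anion, which adds to the non-enolisable aldehyde, and loss of dimethyl phosphate and nitrogen with a 1,2-shift should give the terminal alkyne without touching the benzyl ethers.

Step 7
Reactants: 6 2-iodo-3,4,5,6-tetramethoxyphenyl acetate; 11 1,4-bis(benzyloxy)-2-ethynyl-5-methoxybenzene; 12 carbon monoxide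
Product: 15 2-[2,5-bis(benzyloxy)-4-methoxyphenyl]-5,6,7,8-tetramethoxychromen-4-one, via acetoxyaryl ynone 13 (not isolated), via hydroxyaryl enaminone 14 (not isolated)
Conditions: CO (1 atm), PdCl2(PPh3)2 (5 mol %), dppp (5 mol %), thiourea (5 mol %), DBU (2 equiv), Et2NH, 40 → 60 °C
Reagents that add atoms: none
Why: Pd(0) inserts into the C–I bond of 6, CO migrates in to give the aroyl-palladium, and copper-free coupling with the acetylide of 11 should give ynone 13 (bonds C4a–C4 and C4–C3); diethylamine then removes the acetyl group and adds to the ynone to give enaminone 14, whose phenol oxygen attacks the amine-bearing carbon and expels the amine (bond O1–C2). The closest known reaction type is the carbonylative Sonogashira annulation of ortho-iodophenols and their acetates with terminal alkynes to flavones. Ring C closes in a 6-endo sense, formally 6-endo-dig on the ynone and in practice an addition–elimination at C2 of the enaminone, and no stereocentre is formed. The step needs CO uptake before alkyne transfer and six- over five-membered closure: the electron-rich aryl group migrates to CO quickly and no copper is present to speed direct coupling, while the enaminone leaves C2 as the only electrophilic carbon, so the 5-exo path to the aurone is closed. Regiochemistry on ring A is not in question because iodine sits on the only carbon without oxygen, and the acetate together with a chelating phosphine should keep oxidative addition into this di-ortho-substituted iodide viable.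

Step 8
Reactants: 15 2-[2,5-bis(benzyloxy)-4-methoxyphenyl]-5,6,7,8-tetramethoxychromen-4-one
Product: 16 2-(2,5-dihydroxy-4-methoxyphenyl)-5-hydroxy-6,7,8-trimethoxychromen-4-one
Conditions: BCl3 (1 M in CH2Cl2, 6 equiv), pentamethylbenzene (6 equiv), CH2Cl2, −78 → 0 °C, Ar; then 1 M aq. HCl/THF, rt (degassed)
Reagents that add atoms: none
Why: Lewis-acid ether cleavage: BCl3 with pentamethylbenzene as a non-coordinating benzyl-cation scavenger should remove both aryl benzyl ethers at −78 °C, and on warming the C5 methyl ether, the only one able to form a six-membered boron chelate with the C4 carbonyl, should be cleaved while the 6-, 7-, 8- and 4'-methoxy groups stay.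

Compound list
1 | 1,2,3,4-tetramethoxybenzene | COc1ccc(OC)c(OC)c1OC | starting material
2 | (2,3,4,5-tetramethoxyphenyl)lithium | [Li]c1cc(OC)c(OC)c(OC)c1OC | intermediate
3 | lithium trimethoxy(2,3,4,5-tetramethoxyphenyl)borate | [Li+].CO[B-](OC)(OC)c1cc(OC)c(OC)c(OC)c1OC | intermediate
4 | 2,3,4,5-tetramethoxyphenol | COc1cc(O)c(OC)c(OC)c1OC | intermediate
5 | 2-iodo-3,4,5,6-tetramethoxyphenol | COc1c(O)c(I)c(OC)c(OC)c1OC | intermediate
6 | 2-iodo-3,4,5,6-tetramethoxyphenyl acetate | CC(=O)Oc1c(I)c(OC)c(OC)c(OC)c1OC | intermediate
7 | methoxyhydroquinone (2-methoxybenzene-1,4-diol) | COc1cc(O)ccc1O | starting material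
8 | 1,4-bis(benzyloxy)-2-methoxybenzene | COc1cc(OCc2ccccc2)ccc1OCc1ccccc1 | intermediate
9 | N-[2,5-bis(benzyloxy)-4-methoxybenzylidene]-N-methylmethanaminium chloride | C[N+](C)=Cc1cc(OCc2ccccc2)c(OC)cc1OCc1ccccc1.[Cl-] | intermediate
10 | 2,5-bis(benzyloxy)-4-methoxybenzaldehyde | O=Cc1cc(OCc2ccccc2)c(OC)cc1OCc1ccccc1 | intermediate
11 | 1,4-bis(benzyloxy)-2-ethynyl-5-methoxybenzene | C#Cc1cc(OCc2ccccc2)c(OC)cc1OCc1ccccc1 | intermediate
12 | carbon monoxide | [C-]#[O+] | starting material
13 | 2-{3-[2,5-bis(benzyloxy)-4-methoxyphenyl]prop-2-ynoyl}-3,4,5,6-tetramethoxyphenyl acetate | CC(=O)Oc1c(C(=O)C#Cc2cc(OCc3ccccc3)c(OC)cc2OCc2ccccc2)c(OC)c(OC)c(OC)c1OC | intermediate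
14 | (E)-3-[2,5-bis(benzyloxy)-4-methoxyphenyl]-3-(diethylamino)-1-(2-hydroxy-3,4,5,6-tetramethoxyphenyl)prop-2-en-1-one | CCN(CC)/C(=C/C(=O)c1c(O)c(OC)c(OC)c(OC)c1OC)c1cc(OCc2ccccc2)c(OC)cc1OCc1ccccc1 | intermediate
15 | 2-[2,5-bis(benzyloxy)-4-methoxyphenyl]-5,6,7,8-tetramethoxychromen-4-one | COc1c(OC)c(OC)c2oc(-c3cc(OCc4ccccc4)c(OC)cc3OCc3ccccc3)cc(=O)c2c1OC | intermediate
16 | 2-(2,5-dihydroxy-4-methoxyphenyl)-5-hydroxy-6,7,8-trimethoxychromen-4-one | COc1cc(O)c(-c2cc(=O)c3c(O)c(OC)c(OC)c(OC)c3o2)cc1O | target

Total step count: 8 steps.
Longest linear sequence: 5 steps (steps 4, 5, 6, 7, 8 from methoxyhydroquinone; the A-ring branch, steps 1, 2, 3, 7, 8, is equally long).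

Steps most likely to fail

Step 7. Oxidative addition into the hindered, electron-rich C–I bond may be slow. The aroyl-palladium may be intercepted by diethylamine to give an amide. Coupling may occur without CO uptake and lead on to a benzofuran. The fallback builds ring C by the chalcone route and sets out from phenol 4 and aldehyde 10. Ortho C-acetylation of 4 with AcOH/BF3·OEt2 under heating should give 1-(2-hydroxy-3,4,5,6-tetramethoxyphenyl)ethanone F1. Claisen–Schmidt condensation of F1 with 10 (KOH, EtOH, rt) should give (E)-3-[2,5-bis(benzyloxy)-4-methoxyphenyl]-1-(2-hydroxy-3,4,5,6-tetramethoxyphenyl)prop-2-en-1-one F2. Oxidative cyclisation of F2 with catalytic I2 in DMSO at 120 °C comes back to the route at 15.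

Step 8. Demethylation may run on to C6, next to the boron-bound C5 oxygen, or cleavage may stay incomplete and give mixtures. The freed hydroquinone may also be oxidised by air during work-up. The fallback separates the two events and sets out from 15. Hydrogenolysis (H2, Pd/C, EtOAc/THF, rt) should give 2-(2,5-dihydroxy-4-methoxyphenyl)-5,6,7,8-tetramethoxychromen-4-one F3. Chelation-controlled cleavage of its 5-methyl ether with BCl3 (4 equiv, CH2Cl2, −20 → 0 °C) comes back to the route at 16.

Step 2. The electron-rich para-alkoxyphenol may be oxidised to quinone-type products instead of being iodinated on the ring. The fallback reverses the order of events and sets out from 4. Acetylation (Ac2O, pyridine, DMAP) should give 2,3,4,5-tetramethoxyphenyl acetate F4, which no longer has a free phenol to oxidise. Iodination of F4 at its only free ring carbon with NIS and catalytic TFA in MeCN comes back to the route at 6, bypassing 5.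

Further compounds
F1 | step 7 | 1-(2-hydroxy-3,4,5,6-tetramethoxyphenyl)ethanone | CC(=O)c1c(O)c(OC)c(OC)c(OC)c1OC
F2 | step 7 | (E)-3-[2,5-bis(benzyloxy)-4-methoxyphenyl]-1-(2-hydroxy-3,4,5,6-tetramethoxyphenyl)prop-2-en-1-one | O=C(/C=C/c1cc(OCc2ccccc2)c(OC)cc1OCc1ccccc1)c1c(O)c(OC)c(OC)c(OC)c1OC
F3 | step 8 | 2-(2,5-dihydroxy-4-methoxyphenyl)-5,6,7,8-tetramethoxychromen-4-one | COc1cc(O)c(-c2cc(=O)c3c(OC)c(OC)c(OC)c(OC)c3o2)cc1O
F4 | step 2 | 2,3,4,5-tetramethoxyphenyl acetate | CC(=O)Oc1cc(OC)c(OC)c(OC)c1OC
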